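Ring C is disconnected at C3, the lone CH flanked by C2 (carrying O1 and ring B) and the C4 carbonyl; removing it contracts the pyranone to a 2-aryl-3-oxybenzofuran. In the forward direction dichlorocarbene is inserted into the C2=C3 bond of a 3-silyloxybenzofuran, which in one operation forms C2–C3 and C3–C4, expands the furan to ring C and unmasks the C4 ketone. The precursor carries benzyl ethers on ring A, a silyl enol ether at C3 and a pivalate on the ring B oxygen, installed before C-acylation so that ring B stays inert to bromination, carbene and sulfation; the surplus C3 chlorine is removed together with the benzyl groups.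

Key step: step 6

Remark: the target is taken as the free hydrogen sulfate, so the salt is converted into the acid only in the last operation, cold and briefly, because aryl hydrogen sulfates hydrolyse in acid.

Step 1
Reactants: 1 (3-hydroxy-4-methoxyphenyl)acetonitrile; 2 pivaloyl chloride
Product: 3 5-(cyanomethyl)-2-methoxyphenyl pivalate
Conditions: PivCl (1.1 equiv), Et3N, DMAP (cat.), CH2Cl2, 0 → 25 °C
Reagents that add atoms: pivaloyl chloride 2, CC(C)(C)C(=O)Cl
Why: DMAP-catalysed O-acylation of the only nucleophilic site, the phenol, should give a hindered aryl ester that masks the ring B oxygen against alkylation, bromination and the carbene.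

Step 2
Reactants: 3 5-(cyanomethyl)-2-methoxyphenyl pivalate; 4 phloroglucinol
Product: 6 2-methoxy-5-[2-oxo-2-(2,4,6-trihydroxyphenyl)ethyl]phenyl pivalate, via ketiminium chloride 5 (not isolated)
Conditions: ZnCl2 (0.5 equiv), HCl (g), Et2O, 0 °C; then H2O, 100 °C
Reagents that add atoms: water, O
Why: In this Houben–Hoesch acylation the HCl/ZnCl2-activated nitrile should attack the threefold-symmetric phloroglucinol (one possible regioisomer), the precipitating ketiminium salt stops the reaction at monoacylation, and hot water hydrolyses it to the ketone while the hindered aryl pivalate survives.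

Step 3
Reactants: 6 2-methoxy-5-[2-oxo-2-(2,4,6-trihydroxyphenyl)ethyl]phenyl pivalate; 7 benzyl bromide
Product: 8 5-{2-[2,4-bis(benzyloxy)-6-hydroxyphenyl]-2-oxoethyl}-2-methoxyphenyl pivalate
Conditions: BnBr (2.1 equiv), K2CO3 (2.2 equiv), DMF, 25 °C
Reagents that add atoms: benzyl bromide 7, BrCc1ccccc1
Why: In this Williamson ether synthesis the para hydroxyl and one ortho hydroxyl should be benzylated, whereas the last ortho hydroxyl is locked in a hydrogen bond to the ketone and stays free for the later ring closure.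

Step 4
Reactants: 8 5-{2-[2,4-bis(benzyloxy)-6-hydroxyphenyl]-2-oxoethyl}-2-methoxyphenyl pivalate; 9 CuBr2
Product: 10 5-{2-[2,4-bis(benzyloxy)-6-hydroxyphenyl]-1-bromo-2-oxoethyl}-2-methoxyphenyl pivalate (racemic)
Conditions: CuBr2 (2.1 equiv), EtOAc/CHCl3 (1:1), reflux
Reagents that add atoms: CuBr2 9, [Cu+2].[Br-].[Br-]
Why: Heterogeneous α-bromination of an enolisable aryl benzyl ketone by CuBr2 (divalent copper is reduced to monovalent copper) should halogenate through the chelated enol at the doubly activated benzylic carbon in preference to the arenes, ring B being deactivated by its ester; the product is racemic.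

Step 5
Reactants: 10 5-{2-[2,4-bis(benzyloxy)-6-hydroxyphenyl]-1-bromo-2-oxoethyl}-2-methoxyphenyl pivalate; 11 tert-butyldimethylsilyl triflate
Product: 13 4,6-bis(benzyloxy)-3-(tert-butyldimethylsilyloxy)-2-[4-methoxy-3-(pivaloyloxy)phenyl]benzofuran, via benzofuranone 12 (not isolated)
Conditions: DBU (1.2 equiv), CH2Cl2, Ar, 0 °C; then Et3N (3 equiv), TBSOTf (1.5 equiv), 0 → 25 °C
Reagents that add atoms: tert-butyldimethylsilyl triflate 11, CC(C)(C)[Si](C)(C)OS(=O)(=O)C(F)(F)F
Why: Intramolecular Williamson displacement (5-exo-tet) of the activated benzylic bromide by the ortho phenoxide should close the furanone, and soft enolisation with Et3N/TBSOTf in the same flask then O-silylates the acidic C2–H ketone to the aromatic 3-silyloxybenzofuran, which erases the C2 stereocentre and keeps the oxidation-prone enol away from air.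

Step 6
Reactants: 13 4,6-bis(benzyloxy)-3-(tert-butyldimethylsilyloxy)-2-[4-methoxy-3-(pivaloyloxy)phenyl]benzofuran; 14 sodium trichloroacetate
Product: 17 5,7-bis(benzyloxy)-3-chloro-2-[4-methoxy-3-(pivaloyloxy)phenyl]-4H-chromen-4-one, via dichlorocyclopropane 15 (not isolated), via silyloxyflavylium chloride 16 (not isolated)
Conditions: Cl3CCO2Na (5 equiv, portionwise), anhydrous DME, Ar, 85 °C
Reagents that add atoms: sodium trichloroacetate 14, O=C([O-])C(Cl)(Cl)Cl.[Na+]
Why: Proposed new method: thermal decarboxylation of Cl3CCO2Na releases singlet dichlorocarbene without base, and this electrophile should add in a concerted [2+1] fashion to the benzofuran C2=C3 bond, whose two oxygen substituents (O1 and the silyloxy group) make it the highest-lying π system, to give the gem-dichlorocyclopropane 15. Ionisation of the endo C–Cl bond should then be concerted with disrotatory two-electron electrocyclic cleavage of the former C2–C3 σ bond, assisted by the lone pairs on O1 and on the silyloxy oxygen and driven by formation of the aromatic 4-silyloxyflavylium ion 16, which chloride desilylates to reveal the C4 ketone. The closest known reactions are the dihalocarbene homologation of cyclic silyl enol ethers to 2-halo-enones and the Ciamician–Dennstedt-type carbene ring enlargement of indoles and benzofurans. Ring C is thus closed by ring expansion (the carbene carbon becomes C3 and makes C2–C3 and C3–C4), not by a cyclisation, and no stereocentre remains because both cyclopropane stereocentres return to sp2. The step needs chemoselectivity for C2=C3 over three oxygenated arenes and the benzylic C–H bonds, which the enol ether character of that bond supplies, helped by the electron-poor pivalate on ring B; because the carbene is symmetric, one chlorine necessarily sits endo, the geometry required for ionisation.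

Step 7
Reactants: 17 5,7-bis(benzyloxy)-3-chloro-2-[4-methoxy-3-(pivaloyloxy)phenyl]-4H-chromen-4-one
Product: 18 5,7-dihydroxy-2-[4-methoxy-3-(pivaloyloxy)phenyl]-4H-chromen-4-one
Conditions: H2 (1 atm), 10% Pd/C, NaOAc (2 equiv), THF/MeOH (1:1), 25 °C
Reagents that add atoms: none
Why: Catalytic hydrogenolysis over Pd/C should cleave both aryl benzyl ethers and, with NaOAc taking up the HCl, the activated vinylic C3–Cl bond (hydrodechlorination), while the flavone C2=C3 bond, the aryl ester and the methyl ether are not reduced under one atmosphere of hydrogen.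

Step 8
Reactants: 18 5,7-dihydroxy-2-[4-methoxy-3-(pivaloyloxy)phenyl]-4H-chromen-4-one; 19 sulfur trioxide–pyridine complex
Product: 20 pyridinium 5-hydroxy-2-[4-methoxy-3-(pivaloyloxy)phenyl]-4-oxo-4H-chromen-7-yl sulfate
Conditions: SO3·pyridine (1.5 equiv), pyridine, 25 °C; precipitation with Et2O
Reagents that add atoms: sulfur trioxide–pyridine complex 19, O=S(=O)([O-])[n+]1ccccc1
Why: O-Sulfation with the SO3·pyridine complex should occur only at the acidic, unhindered 7-hydroxyl, because the 5-hydroxyl is tied up in a hydrogen bond to the C4 carbonyl and the ring B oxygen is still acylated.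

Step 9
Reactants: 20 pyridinium 5-hydroxy-2-[4-methoxy-3-(pivaloyloxy)phenyl]-4-oxo-4H-chromen-7-yl sulfate
Product: 22 5-hydroxy-2-(3-hydroxy-4-methoxyphenyl)-4-oxo-4H-chromen-7-yl hydrogen sulfate (luteolin 4'-methyl ether 7-sulfate), via potassium salt 21 (not isolated)
Conditions: K2CO3 (3 equiv), MeOH, 25–40 °C; then 1 M HCl to pH 1–2, 0 °C; C18 desalting (H2O → MeOH), lyophilisation
Reagents that add atoms: none
Why: Carbonate-mediated transesterification (methanolysis) should remove the aryl pivalate without touching the base-stable aryl sulfate monoester, and brief cold acidification with reversed-phase desalting then converts the potassium salt into the free hydrogen sulfate.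

Compound list
1 | (3-hydroxy-4-methoxyphenyl)acetonitrile | COc1ccc(CC#N)cc1O | starting material
2 | pivaloyl chloride | CC(C)(C)C(=O)Cl | starting material
3 | 5-(cyanomethyl)-2-methoxyphenyl pivalate | COc1ccc(CC#N)cc1OC(=O)C(C)(C)C | intermediate
4 | phloroglucinol | Oc1cc(O)cc(O)c1 | starting material
5 | ketiminium chloride of 6 (C=NH2+ in place of C=O; not isolated) | COc1ccc(CC(=[NH2+])c2c(O)cc(O)cc2O)cc1OC(=O)C(C)(C)C.[Cl-] | intermediate
6 | 2-methoxy-5-[2-oxo-2-(2,4,6-trihydroxyphenyl)ethyl]phenyl pivalate | COc1ccc(CC(=O)c2c(O)cc(O)cc2O)cc1OC(=O)C(C)(C)C | intermediate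
7 | benzyl bromide | BrCc1ccccc1 | starting material
8 | 5-{2-[2,4-bis(benzyloxy)-6-hydroxyphenyl]-2-oxoethyl}-2-methoxyphenyl pivalate | COc1ccc(CC(=O)c2c(O)cc(OCc3ccccc3)cc2OCc2ccccc2)cc1OC(=O)C(C)(C)C | intermediate
9 | CuBr2 | [Cu+2].[Br-].[Br-] | starting material
10 | 5-{2-[2,4-bis(benzyloxy)-6-hydroxyphenyl]-1-bromo-2-oxoethyl}-2-methoxyphenyl pivalate (racemic) | COc1ccc(C(Br)C(=O)c2c(O)cc(OCc3ccccc3)cc2OCc2ccccc2)cc1OC(=O)C(C)(C)C | intermediate
11 | tert-butyldimethylsilyl triflate | CC(C)(C)[Si](C)(C)OS(=O)(=O)C(F)(F)F | starting material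
12 | 4,6-bis(benzyloxy)-2-[4-methoxy-3-(pivaloyloxy)phenyl]benzofuran-3(2H)-one (racemic; not isolated) | COc1ccc(C2Oc3cc(OCc4ccccc4)cc(OCc4ccccc4)c3C2=O)cc1OC(=O)C(C)(C)C | intermediate
13 | 4,6-bis(benzyloxy)-3-(tert-butyldimethylsilyloxy)-2-[4-methoxy-3-(pivaloyloxy)phenyl]benzofuran | COc1ccc(-c2oc3cc(OCc4ccccc4)cc(OCc4ccccc4)c3c2O[Si](C)(C)C(C)(C)C)cc1OC(=O)C(C)(C)C | intermediate
14 | sodium trichloroacetate | O=C([O-])C(Cl)(Cl)Cl.[Na+] | starting material
15 | gem-dichlorocyclopropane adduct of 13, CCl2 bridging C2 and C3 of the 2,3-dihydrobenzofuran (cis-fused, racemic; not isolated) | COc1ccc(C23Oc4cc(OCc5ccccc5)cc(OCc5ccccc5)c4C2(O[Si](C)(C)C(C)(C)C)C3(Cl)Cl)cc1OC(=O)C(C)(C)C | intermediate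
16 | 5,7-bis(benzyloxy)-4-(tert-butyldimethylsilyloxy)-3-chloro-2-[4-methoxy-3-(pivaloyloxy)phenyl]chromenylium chloride (not isolated) | COc1ccc(-c2[o+]c3cc(OCc4ccccc4)cc(OCc4ccccc4)c3c(O[Si](C)(C)C(C)(C)C)c2Cl)cc1OC(=O)C(C)(C)C.[Cl-] | intermediate
17 | 5,7-bis(benzyloxy)-3-chloro-2-[4-methoxy-3-(pivaloyloxy)phenyl]-4H-chromen-4-one | COc1ccc(-c2oc3cc(OCc4ccccc4)cc(OCc4ccccc4)c3c(=O)c2Cl)cc1OC(=O)C(C)(C)C | intermediate
18 | 5,7-dihydroxy-2-[4-methoxy-3-(pivaloyloxy)phenyl]-4H-chromen-4-one | COc1ccc(-c2cc(=O)c3c(O)cc(O)cc3o2)cc1OC(=O)C(C)(C)C | intermediate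
19 | sulfur trioxide–pyridine complex | O=S(=O)([O-])[n+]1ccccc1 | starting material
20 | pyridinium 5-hydroxy-2-[4-methoxy-3-(pivaloyloxy)phenyl]-4-oxo-4H-chromen-7-yl sulfate | COc1ccc(-c2cc(=O)c3c(O)cc(OS(=O)(=O)[O-])cc3o2)cc1OC(=O)C(C)(C)C.c1cc[nH+]cc1 | intermediate
21 | potassium 5-hydroxy-2-(3-hydroxy-4-methoxyphenyl)-4-oxo-4H-chromen-7-yl sulfate (not isolated) | COc1ccc(-c2cc(=O)c3c(O)cc(OS(=O)(=O)[O-])cc3o2)cc1O.[K+] | intermediate
22 | 5-hydroxy-2-(3-hydroxy-4-methoxyphenyl)-4-oxo-4H-chromen-7-yl hydrogen sulfate (no stereocentres) | COc1ccc(-c2cc(=O)c3c(O)cc(OS(=O)(=O)O)cc3o2)cc1O | target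

Total step count: 9. Longest linear sequence: 9 steps (1 → 22).

Steps most likely to fail

Step 6 (key step). The carbene may be consumed before it adds to the hindered, tetrasubstituted C2=C3 bond, may attack ring A instead, or the cyclopropane may simply desilylate without ring enlargement. The fallback builds ring C by known Baker–Venkataraman-type chemistry and sets out from benzyl bromide 7 and pivaloyl chloride 2. Commercial 2,4,6-trihydroxyacetophenone would be dibenzylated with 7 (K2CO3, DMF) to 1-[2,4-bis(benzyloxy)-6-hydroxyphenyl]ethanone F1. Commercial 3-hydroxy-4-methoxybenzoic acid would be acylated with 2 to 4-methoxy-3-(pivaloyloxy)benzoic acid F2 and converted with (COCl)2 into 4-methoxy-3-(pivaloyloxy)benzoyl chloride F3. The dilithium salt of F1 (LiN(SiMe3)2, THF, −78 °C) would be C-acylated by F3 to the 1,3-diketone F4, and acid-catalysed cyclodehydration (p-TsOH, toluene, reflux) should give 5,7-bis(benzyloxy)-2-[4-methoxy-3-(pivaloyloxy)phenyl]-4H-chromen-4-one F5. Hydrogenolysis of F5 under the conditions of step 7 rejoins the route at 18.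

Step 4. Electrophilic bromination of the very electron-rich ring A at its free positions, or HBr-induced debenzylation, may compete with α-bromination. The fallback uses no halogen and sets out from 8. Regitz diazo transfer (4-acetamidobenzenesulfonyl azide, DBU, MeCN) should give the diazo ketone F6. Rh2(OAc)4 (cat.) in CH2Cl2 would then effect intramolecular O–H insertion of the rhodium carbene into the ortho phenol, giving benzofuranone 12 directly. The route is rejoined at 12, which is silylated as in the second half of step 5.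

Step 8. Sulfation of the acidic, weakly nucleophilic 7-hydroxyl may stall, forcing it may sulfate the chelated 5-hydroxyl as well, and the polar salt may be lost on purification. The fallback introduces the sulfate as a neutral protected diester and sets out from 18. 2,2,2-Trichloroethyl chlorosulfate, Et3N and DMAP in THF should give the aryl 2,2,2-trichloroethyl sulfate F7, which can be chromatographed on silica. Zn dust and HCO2NH4 in MeOH would release the monoester by reductive fragmentation as the ammonium sulfate F8. F8 enters step 9 in place of 20 and rejoins the route at the potassium salt 21.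

Further compounds
F1 | step 6 | 1-[2,4-bis(benzyloxy)-6-hydroxyphenyl]ethanone | CC(=O)c1c(O)cc(OCc2ccccc2)cc1OCc1ccccc1
F2 | step 6 | 4-methoxy-3-(pivaloyloxy)benzoic acid | COc1ccc(C(=O)O)cc1OC(=O)C(C)(C)C
F3 | step 6 | 4-methoxy-3-(pivaloyloxy)benzoyl chloride | COc1ccc(C(=O)Cl)cc1OC(=O)C(C)(C)C
F4 | step 6 | 5-{3-[2,4-bis(benzyloxy)-6-hydroxyphenyl]-3-oxopropanoyl}-2-methoxyphenyl pivalate | COc1ccc(C(=O)CC(=O)c2c(O)cc(OCc3ccccc3)cc2OCc2ccccc2)cc1OC(=O)C(C)(C)C
F5 | step 6 | 5,7-bis(benzyloxy)-2-[4-methoxy-3-(pivaloyloxy)phenyl]-4H-chromen-4-one | COc1ccc(-c2cc(=O)c3c(OCc4ccccc4)cc(OCc4ccccc4)cc3o2)cc1OC(=O)C(C)(C)C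
F6 | step 4 | 5-{2-[2,4-bis(benzyloxy)-6-hydroxyphenyl]-1-diazo-2-oxoethyl}-2-methoxyphenyl pivalate | COc1ccc(C(=[N+]=[N-])C(=O)c2c(O)cc(OCc3ccccc3)cc2OCc2ccccc2)cc1OC(=O)C(C)(C)C
F7 | step 8 | 5-hydroxy-2-[4-methoxy-3-(pivaloyloxy)phenyl]-4-oxo-4H-chromen-7-yl 2,2,2-trichloroethyl sulfate | COc1ccc(-c2cc(=O)c3c(O)cc(OS(=O)(=O)OCC(Cl)(Cl)Cl)cc3o2)cc1OC(=O)C(C)(C)C
F8 | step 8 | ammonium 5-hydroxy-2-[4-methoxy-3-(pivaloyloxy)phenyl]-4-oxo-4H-chromen-7-yl sulfate | COc1ccc(-c2cc(=O)c3c(O)cc(OS(=O)(=O)[O-])cc3o2)cc1OC(=O)C(C)(C)C.[NH4+]
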